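## Retrosynthetic overview

- **Feature:** ring A carries six different positions (C1 CH2OH, C2 arylmethyl, C3 OH, C4 OH, C5 Br, C6 H). Its adjacent C3/C4 hydroxyls are read as the doubly enolised form of a 1,2-dione whose alpha carbons are C2 and C5.
- **Late disconnections:** the C1 CH2OH comes from a methyl ester, the ring-B phenol from its methyl ether, and C5-Br from electrophilic bromination of the free catechol ester.
- **Core disconnection:** C1-C2 and C5-C6 form by a Diels-Alder reaction of methyl propiolate with the bis(silyl enol ether) of 5-(3-bromo-4-methoxyphenyl)pentane-2,3-dione. Dehydrogenation follows.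
- **Dione:** it comes from benzylation of the only possible enolate of mono-ketalised biacetyl, then ketal hydrolysis.
- **Ring order:** ring B is bought. Ring A is the only ring built, closed in step 4 and aromatised in step 5.

Key step: step 4

Remark: the ring-A locants above are used throughout. The target has no stereocentre. The one centre created in step 4 (C2) is racemic and is removed in step 5.

## Route

Step 1
Reactants: 1 3,3-dimethoxybutan-2-one; 2 3-bromo-4-methoxybenzyl bromide
Product: 4 1-(3-bromo-4-methoxyphenyl)-4,4-dimethoxypentan-3-one, via lithium enolate 3 (not isolated)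
Conditions: LiN(iPr)2 (LDA, commercial solution, 1.1 equiv), THF, −78 °C, slow addition of 1; then 2 (0.9 equiv), −78 → 0 °C
Reagents that add atoms: none
Why: Ketone 1 can enolise only at its acetyl methyl group because the other flank is a fully substituted ketal carbon, so the lithium enolate alkylation (SN2 on a reactive benzylic bromide, with the enolate in slight excess to limit double alkylation) builds the chain without regiochemical ambiguity and leaves the aryl bromide untouched.

Step 2
Reactants: 4 1-(3-bromo-4-methoxyphenyl)-4,4-dimethoxypentan-3-one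
Product: 5 5-(3-bromo-4-methoxyphenyl)pentane-2,3-dione
Conditions: CF3CO2H/H2O (1:1), CH2Cl2, 0 °C → rt
Reagents that add atoms: water, O
Why: Acid-catalysed ketal hydrolysis unmasks the second carbonyl, aqueous trifluoroacetic acid being used because the adjacent ketone slows oxocarbenium formation, and the aryl bromide and aryl methyl ether are inert to it.

Step 3
Reactants: 5 5-(3-bromo-4-methoxyphenyl)pentane-2,3-dione
Product: 6 (Z)-5-(3-bromo-4-methoxyphenyl)-2,3-bis(trimethylsilyloxy)penta-1,3-diene
Conditions: Me3SiOTf (2.5 equiv), Et3N (4 equiv), Et2O, 0 °C → rt; pentane, cold aq NaHCO3 wash; used crude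
Reagents that add atoms: trimethylsilyl triflate, C[Si](C)(C)OS(=O)(=O)C(F)(F)F
Why: Soft enolisation with silyl triflate and amine, known for biacetyl and its homologues, silylates both carbonyl oxygens, each carbonyl having one enolisable flank (CH3 or CH2), and the reversible conditions should favour the Z trisubstituted enol ether, in which the arylmethyl group sits cis to the slim O-silyl group and trans to the branched silyloxyvinyl unit.

Step 4
Reactants: 6 (Z)-5-(3-bromo-4-methoxyphenyl)-2,3-bis(trimethylsilyloxy)penta-1,3-diene; 7 methyl propiolate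
Product: 8 racemic methyl 6-(3-bromo-4-methoxybenzyl)-4,5-bis(trimethylsilyloxy)cyclohexa-1,4-diene-1-carboxylate
Conditions: 7 (3 equiv), toluene (about 1 M), BHT (cat.), base-washed sealed tube, Ar, 110 °C; volatiles removed in vacuo; used crude
Reagents that add atoms: none
Why: A concerted but asynchronous normal-electron-demand Diels-Alder reaction pairs the HOMO of diene 6, raised by its two silyloxy donors, with the LUMO of the acetylenic ester; the closest known reactions are the thermal additions of 2,3-bis(trimethylsilyloxy)buta-1,3-diene and related bis(silyl enol ethers) of 1,2-diketones to propiolates and acetylenedicarboxylates. Ring A closes in an intermolecular (4+2) mode, C5-C6 and C1-C2 forming in one step to give a cyclohexa-1,4-diene whose C3=C4 double bond already carries both oxygens and whose C1=C6 double bond carries the ester. The only new stereocentre, C2, has no controlling element (achiral partners and a linear dienophile with no endo/exo issue), so 8 is racemic, which is harmless because step 5 makes C2 trigonal. The step needs ortho regioselectivity: the C3 and C4 oxygen donors push the terminal coefficients in opposite senses and roughly offset each other, so the alkyl group on the C2 terminus decides, leaving the larger coefficient and the smaller steric demand at the unsubstituted CH2 terminus (future C5), which leads the bonding to the electrophilic beta carbon of 7 (future C6). The Z geometry of 6 points the arylmethyl chain away from the diene interior, so the s-cis conformer is accessible and no 1,5-hydrogen shift can drain the diene. Acid-free thermal conditions without a Lewis acid are chosen so that the enol ethers react as a diene and not as Mukaiyama-Michael donors.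

Step 5
Reactants: 8 racemic methyl 6-(3-bromo-4-methoxybenzyl)-4,5-bis(trimethylsilyloxy)cyclohexa-1,4-diene-1-carboxylate
Product: 10 methyl 2-(3-bromo-4-methoxybenzyl)-3,4-dihydroxybenzoate, via bis(trimethylsilyl) ether 9 (not isolated)
Conditions: DDQ (1.05 equiv), toluene, 0 °C → rt, filter; then MeOH, HCl in MeOH (cat.), rt; chromatography
Reagents that add atoms: none
Why: In this quinone dehydrogenation DDQ removes a doubly allylic hydride from C5 or C2 to give a silyloxy-stabilised cation that loses a proton to the arene, which erases the C2 centre, and the aryl silyl ethers that shield the catechol from over-oxidation while DDQ is present are then cleaved by acid-catalysed methanolysis.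

Step 6
Reactants: 10 methyl 2-(3-bromo-4-methoxybenzyl)-3,4-dihydroxybenzoate
Product: 11 methyl 5-bromo-2-(3-bromo-4-methoxybenzyl)-3,4-dihydroxybenzoate
Conditions: Br2 (1.0 equiv), AcOH, 15 °C → rt
Reagents that add atoms: bromine, BrBr
Why: This electrophilic aromatic bromination follows the pattern of protocatechuic esters and aldehydes, since C5 is ortho to the C4 hydroxyl, para to the C2 alkyl group and meta to the ester whereas C6 is ortho to the ester, and ring B, a 2-bromoanisole without a free hydroxyl, is far less nucleophilic than the free catechol, so one equivalent of bromine should be consumed at C5.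

Step 7
Reactants: 11 methyl 5-bromo-2-(3-bromo-4-methoxybenzyl)-3,4-dihydroxybenzoate
Product: 12 methyl 5-bromo-2-(3-bromo-4-hydroxybenzyl)-3,4-dihydroxybenzoate
Conditions: BBr3 (5 equiv), CH2Cl2, −78 → 0 °C; ice-water
Reagents that add atoms: none
Why: Lewis-acid aryl methyl ether cleavage (bromide attack on the O-methyl group of the boron complex) frees the ring-B phenol at temperatures at which the ortho-substituted methyl ester should persist, and it is placed before the reduction because BBr3 would ionise a p-hydroxybenzyl alcohol.

Step 8
Reactants: 12 methyl 5-bromo-2-(3-bromo-4-hydroxybenzyl)-3,4-dihydroxybenzoate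
Product: 13 6-bromo-3-(3-bromo-4-hydroxybenzyl)-4-(hydroxymethyl)benzene-1,2-diol (target)
Conditions: iBu2AlH (DIBAL-H, 7 equiv), THF, −78 → 0 °C; aq KNaC4H4O6 (potassium sodium tartrate), about pH 6, degassed
Reagents that add atoms: none
Why: Excess iBu2AlH first converts the three phenols into covalent aluminium phenoxides, which deactivate the ester less than alkali phenoxides do, and then performs the usual hydride reduction of an ester to a primary alcohol at or below 0 °C, where aryl bromides are inert and loss of the benzylic oxygen through a quinone methide is slow, while the near-neutral tartrate work-up avoids acid ionisation of the product.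

## Compound list

1 | 3,3-dimethoxybutan-2-one | CC(=O)C(C)(OC)OC | starting material
2 | 3-bromo-4-methoxybenzyl bromide | COc1ccc(CBr)cc1Br | starting material
3 | lithium 3,3-dimethoxybut-1-en-2-olate (lithium enolate of 1) | [Li]OC(=C)C(C)(OC)OC | intermediate
4 | 1-(3-bromo-4-methoxyphenyl)-4,4-dimethoxypentan-3-one | CC(OC)(OC)C(=O)CCc1ccc(OC)c(Br)c1 | intermediate
5 | 5-(3-bromo-4-methoxyphenyl)pentane-2,3-dione | CC(=O)C(=O)CCc1ccc(OC)c(Br)c1 | intermediate
6 | (Z)-5-(3-bromo-4-methoxyphenyl)-2,3-bis(trimethylsilyloxy)penta-1,3-diene | C=C(O[Si](C)(C)C)/C(O[Si](C)(C)C)=C/Cc1ccc(OC)c(Br)c1 | intermediate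
7 | methyl propiolate | C#CC(=O)OC | starting material
8 | racemic methyl 6-(3-bromo-4-methoxybenzyl)-4,5-bis(trimethylsilyloxy)cyclohexa-1,4-diene-1-carboxylate | COC(=O)C1=CCC(O[Si](C)(C)C)=C(O[Si](C)(C)C)C1Cc1ccc(OC)c(Br)c1 | intermediate
9 | methyl 2-(3-bromo-4-methoxybenzyl)-3,4-bis(trimethylsilyloxy)benzoate | COC(=O)c1ccc(O[Si](C)(C)C)c(O[Si](C)(C)C)c1Cc1ccc(OC)c(Br)c1 | intermediate
10 | methyl 2-(3-bromo-4-methoxybenzyl)-3,4-dihydroxybenzoate | COC(=O)c1ccc(O)c(O)c1Cc1ccc(OC)c(Br)c1 | intermediate
11 | methyl 5-bromo-2-(3-bromo-4-methoxybenzyl)-3,4-dihydroxybenzoate | COC(=O)c1cc(Br)c(O)c(O)c1Cc1ccc(OC)c(Br)c1 | intermediate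
12 | methyl 5-bromo-2-(3-bromo-4-hydroxybenzyl)-3,4-dihydroxybenzoate | COC(=O)c1cc(Br)c(O)c(O)c1Cc1ccc(O)c(Br)c1 | intermediate
13 | 6-bromo-3-(3-bromo-4-hydroxybenzyl)-4-(hydroxymethyl)benzene-1,2-diol | OCc1cc(Br)c(O)c(O)c1Cc1ccc(O)c(Br)c1 | target

Total step count: 8
Longest linear sequence: 8 steps (1 → 13)

## Steps most likely to fail

**1. Step 4 (cycloaddition).**
- **Risk:** The diene may populate its s-cis conformer poorly and the alkyne is only a moderate dienophile. Slow addition could therefore be overtaken by protodesilylation or thermal decay of the diene, and the ortho regioselectivity could erode at the temperature needed.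
- **Fallback (from 6, back at 9):** An olefinic propiolate equivalent of the same polarisation replaces the alkyne. Diene 6 and methyl 2-chloroacrylate in toluene at 80-100 °C should give methyl 2-(3-bromo-4-methoxybenzyl)-1-chloro-3,4-bis(trimethylsilyloxy)cyclohex-3-ene-1-carboxylate F1, a diastereomer mixture of no consequence.
- Dry DBU in toluene then removes hydrogen chloride. This gives 8, its conjugated isomer methyl 2-(3-bromo-4-methoxybenzyl)-3,4-bis(trimethylsilyloxy)cyclohexa-1,3-diene-1-carboxylate F2, or both.
- Both dienes are at the dihydroarene oxidation level, and the DDQ treatment of step 5 converts them into 9.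

**2. Step 3 (double silylation).**
- **Risk:** The second enolisation may stall and the enol ether geometry may be poorly controlled. Trimethylsilyl groups may also be lost by hydrolysis during isolation, and the product cannot be purified.
- **Fallback (from 5, back at 10):** The route moves to an isolable silyl series. Dione 5 with tBuMe2SiOTf and Et3N in CH2Cl2 should give (Z)-5-(3-bromo-4-methoxyphenyl)-2,3-bis(tert-butyldimethylsilyloxy)penta-1,3-diene F3. It is chromatographed on Et3N-deactivated silica, so that the unreactive geometric isomer is removed.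
- F3 and 7 in xylene at 130-140 °C give racemic methyl 6-(3-bromo-4-methoxybenzyl)-4,5-bis(tert-butyldimethylsilyloxy)cyclohexa-1,4-diene-1-carboxylate F4.
- DDQ gives methyl 2-(3-bromo-4-methoxybenzyl)-3,4-bis(tert-butyldimethylsilyloxy)benzoate F5, and Bu4NF buffered with AcOH in THF releases 10.

**3. Step 8 (reduction of the triphenol ester).**
- **Risk:** The reduction may stall because of the electron-rich phenoxide para to the ester. Over-reduction may occur by loss of the benzylic oxygen through a quinone methide. Material may also be lost through aluminium chelation of the catechol in the work-up.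
- **Fallback (from 12, back at 13):** The phenols are protected, the ester reduced, and the protection removed. Compound 12 with tBuMe2SiOTf and 2,6-lutidine in CH2Cl2 should give methyl 5-bromo-2-[3-bromo-4-(tert-butyldimethylsilyloxy)benzyl]-3,4-bis(tert-butyldimethylsilyloxy)benzoate F6.
- iBu2AlH (2.5 equiv) in CH2Cl2 at −78 °C gives {5-bromo-2-[3-bromo-4-(tert-butyldimethylsilyloxy)benzyl]-3,4-bis(tert-butyldimethylsilyloxy)phenyl}methanol F7.
- Bu4NF buffered with AcOH in THF at 0 °C gives 13.

## Further compounds

F1 | step 4 | methyl 2-(3-bromo-4-methoxybenzyl)-1-chloro-3,4-bis(trimethylsilyloxy)cyclohex-3-ene-1-carboxylate (diastereomer mixture, racemic) | COC(=O)C1(Cl)CCC(O[Si](C)(C)C)=C(O[Si](C)(C)C)C1Cc1ccc(OC)c(Br)c1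
F2 | step 4 | methyl 2-(3-bromo-4-methoxybenzyl)-3,4-bis(trimethylsilyloxy)cyclohexa-1,3-diene-1-carboxylate | COC(=O)C1=C(Cc2ccc(OC)c(Br)c2)C(O[Si](C)(C)C)=C(O[Si](C)(C)C)CC1
F3 | step 3 | (Z)-5-(3-bromo-4-methoxyphenyl)-2,3-bis(tert-butyldimethylsilyloxy)penta-1,3-diene | C=C(O[Si](C)(C)C(C)(C)C)/C(O[Si](C)(C)C(C)(C)C)=C/Cc1ccc(OC)c(Br)c1
F4 | step 3 | racemic methyl 6-(3-bromo-4-methoxybenzyl)-4,5-bis(tert-butyldimethylsilyloxy)cyclohexa-1,4-diene-1-carboxylate | COC(=O)C1=CCC(O[Si](C)(C)C(C)(C)C)=C(O[Si](C)(C)C(C)(C)C)C1Cc1ccc(OC)c(Br)c1
F5 | step 3 | methyl 2-(3-bromo-4-methoxybenzyl)-3,4-bis(tert-butyldimethylsilyloxy)benzoate | COC(=O)c1ccc(O[Si](C)(C)C(C)(C)C)c(O[Si](C)(C)C(C)(C)C)c1Cc1ccc(OC)c(Br)c1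
F6 | step 8 | methyl 5-bromo-2-[3-bromo-4-(tert-butyldimethylsilyloxy)benzyl]-3,4-bis(tert-butyldimethylsilyloxy)benzoate | COC(=O)c1cc(Br)c(O[Si](C)(C)C(C)(C)C)c(O[Si](C)(C)C(C)(C)C)c1Cc1ccc(O[Si](C)(C)C(C)(C)C)c(Br)c1
F7 | step 8 | {5-bromo-2-[3-bromo-4-(tert-butyldimethylsilyloxy)benzyl]-3,4-bis(tert-butyldimethylsilyloxy)phenyl}methanol | OCc1cc(Br)c(O[Si](C)(C)C(C)(C)C)c(O[Si](C)(C)C(C)(C)C)c1Cc1ccc(O[Si](C)(C)C(C)(C)C)c(Br)c1
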